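Readings and results are calculated on assumed constants; scatter was added.

3 questions stand at the end of this run, and we reckon towards them by one count: how many half-lives of left-handed substrate fit into the time.

common to all: free catalyst 0.05 mol%; racemization catalyst 3.8 mol%; impurity 31 µM

| charge | left-handed substrate | right-handed substrate | reagent | remark | time |
|---|---|---|---|---|---|
| Saturday's | 0.48 M | 0.48 M | 4 equiv | run made earlier |  |
| flask | 0.24 M | 0.24 M | 4.00 equiv |  | 15 min |

Saturday's run (percent of the left-handed substrate and right-handed substrate together charged)

| time / min | left-handed substrate / % | right-handed substrate / % |
|---|---|---|
| 0.333 | 40 | 48 |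
| 0.500 | 36 | 49 |
| 0.833 | 30 | 47 |
| 1.33 | 23 | 45 |
| 2.00 | 16 | 47 |
| 3.00 | 11 | 42 |
| 5.00 | 3 | 37 |

(each reading ± 2 percentage points)

- free catalyst is single-handed; left-handed substrate and right-handed substrate are mirror images of each other, charged as a racemate, each of them at the stated concentration
- what may be going on: left-handed substrate + racemization catalyst <-> right-handed substrate + racemization catalyst; reagent + free catalyst + left-handed substrate -> free catalyst + left-handed product; reagent + racemization catalyst -> spent catalyst A; free catalyst + impurity -> spent catalyst B; reagent + free catalyst + right-handed substrate -> free catalyst + right-handed product
- an excess is the difference of the two amounts in percent of their sum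
- an excess is below zero if the other one leads
- no earlier run changes the charge of racemization catalyst; that part of a forecast is a guess
- no earlier run changes the charge of free catalyst; that part of a forecast is a guess

* part of the left-handed substrate and right-handed substrate charged together that has reacted at 15 min
* excess of left-handed product over right-handed product in the product at 15 min
* excess of right-handed substrate over left-handed substrate among what is left of the two at 15 min

We climb the time scales from the fastest. First comes the impurity, which we assume binds free catalyst one to one before Saturday's first reading; no run tests this. In this flask that leaves 74.2 % of the free catalyst working, so a quarter would be tied up, against 87.1 % working on Saturday.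

Next comes the left-handed substrate. Saturday's readings fall at 0.555 min⁻¹, a pseudo-first-order reading. We count no refill from racemization, since that substrate kept falling to 3 % at 5.00 min. Taking first order in reagent and in working catalyst, this flask runs at 0.213 of Saturday's rate, so its half-life is 5.87 min. The half-life count, time divided by half-life, is then 2.56, and 17.0 % of the left-handed charge should remain.

Slowest is the right-handed substrate. Its Saturday fall, direct reaction and any racemization lumped together and scaled alike, gives a half-life of 58.4 min, longer than the run. So on a repeat we would watch the left-handed substrate.

The forecast says 54 % reacted, 78 % and 70 %. It scales Saturday's rates by about 0.23, not our 0.213, “Assuming first order in reagent and catalyst”, so its figures are its own.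

The flask gives 49.2 %, 81.3 % and 71.1 %, each within the forecast's margin.

    left-handed substrate + racemization catalyst ⇌ right-handed substrate + racemization catalyst, rate k1*[racemization catalyst]*[left-handed substrate] forward; the back reaction follows from the equilibrium constant (k = 0.622 L mol⁻¹ s⁻¹)
    reagent + free catalyst + left-handed substrate → free catalyst + left-handed product (k = 30.9 L² mol⁻² s⁻¹)
    reagent + racemization catalyst → spent catalyst A (k = 0.0179 L mol⁻¹ s⁻¹)
    free catalyst + impurity → spent catalyst B (k = 89200 L mol⁻¹ s⁻¹)
    reagent + free catalyst + right-handed substrate → free catalyst + right-handed product (k = 1.57 L² mol⁻² s⁻¹)

At 15 min this flask holds 15 % of its left-handed charge, against our 17.0 %. In the neighbour with 5.3 × 10⁻⁵ M of impurity, the same reckoning leaves 55.8 % of the free catalyst working, so the count drops to 1.93 and 26.2 % of the left-handed charge should remain. That neighbour holds 23 %, with 43.8 % reacted, 83.4 % and 59.9 %. In that neighbour the right-handed substrate, at 44.9 %, stands above the left-handed product, at 40.2 %.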